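**Strategy.** The route rests on cutting the C3–C4 bond of the hept-5-ene side chain, the bond between the two acetoxy-bearing carbons that lie between the C5=C6 alkene and the C2 tertiary carbinol. This O–C–C–O unit next to a carbinol carbon is read as a glycolate aldol: an anti-selective lithium aldol joins an (E)-enal carrying the whole cyclohexane ring to a glycolate enolate locked in a butane-2,3-diacetal 1,4-dioxan-2-one ring. One operation forms the bond and both carbinol stereocentres; the temporary ring is cleaved afterwards and its carbonyl carbon becomes the CMe2OH carbon. The enal comes from (S)-carvone, whose C5 centre steers the ring stereocentres and is then inverted by equilibration.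

Key step: step 12

Remark: the carbinol centre of 5 is not controlled and is destroyed in step 4, so its SMILES leaves that centre open.

**Route**

Step 1
Reactants: 1 (S)-carvone
Product: 2 (5S)-5-acetyl-2-methylcyclohex-2-en-1-one
Conditions: O3, CH2Cl2/MeOH, −78 °C; then Me2S
Reagents that add atoms: ozone, O=[O+][O-]
Why: Chemoselective ozonolysis, because the electron-rich 1,1-disubstituted isopropenyl alkene reacts much faster than the electron-poor enone alkene, and the neutral reductive work-up should leave the C5 stereocentre untouched.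

Step 2
Reactants: 2 (5S)-5-acetyl-2-methylcyclohex-2-en-1-one
Product: 3 (5S)-2-methyl-5-(2-methyl-1,3-dioxolan-2-yl)cyclohex-2-en-1-one
Conditions: TMSOCH2CH2OTMS, TMSOTf (cat.), CH2Cl2, −78 °C
Reagents that add atoms: 1,2-bis(trimethylsilyloxy)ethane, C[Si](C)(C)OCCO[Si](C)(C)C
Why: Silyl-triflate-catalysed ketalisation protects the saturated methyl ketone much faster than the conjugated ring ketone and avoids protic acid that could enolise and racemise C5, so the future acetyl group is masked against the enolate, hydrazine and base steps.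

Step 3
Reactants: 3 (5S)-2-methyl-5-(2-methyl-1,3-dioxolan-2-yl)cyclohex-2-en-1-one
Product: 5 (2S,3R,5S)-2-(1-hydroxyethyl)-2-methyl-5-(2-methyl-1,3-dioxolan-2-yl)-3-(prop-1-en-2-yl)cyclohexan-1-one, via bromomagnesium enolate 4 (not isolated)
Conditions: CH2=C(CH3)MgBr, CuBr·SMe2 (cat.), THF, −40 °C; then MeCHO, −78 °C; aq. NH4Cl
Reagents that add atoms: isopropenylmagnesium bromide, CC(=C)[Mg]Br; acetaldehyde, CC=O
Why: Copper-catalysed conjugate addition occurs by axial attack anti to the C5 substituent (3,5-trans), and the tetrasubstituted enolate 4, whose new C3 group sits pseudoaxial to avoid A(1,2) strain with the C2 methyl, undergoes the aldol reaction with acetaldehyde on the face anti to that group, which sets the quaternary C2 centre with methyl cis and the two-carbon unit trans to the isopropenyl group.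

Step 4
Reactants: 5 (2S,3R,5S)-2-(1-hydroxyethyl)-2-methyl-5-(2-methyl-1,3-dioxolan-2-yl)-3-(prop-1-en-2-yl)cyclohexan-1-one
Product: 6 (2R,3R,5S)-2-ethenyl-2-methyl-5-(2-methyl-1,3-dioxolan-2-yl)-3-(prop-1-en-2-yl)cyclohexan-1-one
Conditions: Martin sulfurane, CH2Cl2, 0 °C → rt
Reagents that add atoms: none
Why: Sulfurane-mediated dehydration proceeds by E2 elimination of the alkoxysulfonium intermediate, and because the neighbouring ring carbon is quaternary the only β-hydrogens are those of the methyl group, so the terminal vinyl group is the only possible alkene and no stereocentre is touched.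

Step 5
Reactants: 6 (2R,3R,5S)-2-ethenyl-2-methyl-5-(2-methyl-1,3-dioxolan-2-yl)-3-(prop-1-en-2-yl)cyclohexan-1-one
Product: 7 2-[(1R,3R,4R)-4-ethenyl-4-methyl-3-(prop-1-en-2-yl)cyclohexyl]-2-methyl-1,3-dioxolane
Conditions: N2H4·H2O, KOH, diethylene glycol, 130 → 200 °C, Ar
Reagents that add atoms: none
Why: Wolff–Kishner reduction (Huang-Minlon procedure) turns C=O into CH2 through the hydrazone anion and loss of N2, and the ketal, the isolated alkenes and the non-enolisable quaternary α-centre should tolerate hot hydroxide when oxygen is excluded to prevent diimide reduction of the vinyl group.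

Step 6
Reactants: 7 2-[(1R,3R,4R)-4-ethenyl-4-methyl-3-(prop-1-en-2-yl)cyclohexyl]-2-methyl-1,3-dioxolane
Product: 9 1-[(1S,3R,4R)-4-ethenyl-4-methyl-3-(prop-1-en-2-yl)cyclohexyl]ethan-1-one, via axial methyl ketone 8 (not isolated)
Conditions: 1 M HCl, THF, rt; then NaOMe, MeOH, rt
Reagents that add atoms: water, O
Why: Acid hydrolysis of the dioxolane gives the axial ketone 8, and base-mediated enolisation then epimerises the α-carbon to the thermodynamically favoured equatorial acetyl isomer (cis to the equatorial isopropenyl group in a chair anchored by the trans-diequatorial vinyl/isopropenyl pair), which inverts the former carvone centre to the required (1S) configuration, the minor epimer being re-equilibrated.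

Step 7
Reactants: 9 1-[(1S,3R,4R)-4-ethenyl-4-methyl-3-(prop-1-en-2-yl)cyclohexyl]ethan-1-one
Product: 10 (2E)-3-[(1S,3R,4R)-4-ethenyl-4-methyl-3-(prop-1-en-2-yl)cyclohexyl]-N-methoxy-N-methylbut-2-enamide
Conditions: (EtO)2P(O)CH2C(O)N(OMe)Me, NaH, THF, 0 °C → reflux
Reagents that add atoms: diethyl [2-(methoxy(methyl)amino)-2-oxoethyl]phosphonate, CCOP(=O)(CC(=O)N(C)OC)OCC
Why: Horner–Wadsworth–Emmons olefination of the methyl ketone with a stabilised phosphonate anion is reversible before elimination and places the larger cyclohexyl group trans to the amide, so the (E)-trisubstituted alkene should predominate and is separated from the (Z)-isomer by chromatography.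

Step 8
Reactants: 10 (2E)-3-[(1S,3R,4R)-4-ethenyl-4-methyl-3-(prop-1-en-2-yl)cyclohexyl]-N-methoxy-N-methylbut-2-enamide
Product: 11 (2E)-3-[(1S,3R,4R)-4-ethenyl-4-methyl-3-(prop-1-en-2-yl)cyclohexyl]but-2-enal
Conditions: DIBAL-H, THF, −78 °C; aq. Rochelle salt
Reagents that add atoms: none
Why: Hydride addition to the N-methoxy-N-methylamide gives a stable five-membered aluminium chelate that collapses to the aldehyde only on work-up, so the reduction should stop at the (E)-enal without 1,4-reduction or over-reduction.

Step 9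
Reactants: 12 (R)-3-chloropropane-1,2-diol
Product: 13 (2R,3R,5R)-5-(chloromethyl)-2,3-dimethoxy-2,3-dimethyl-1,4-dioxane
Conditions: butane-2,3-dione, HC(OMe)3, CSA (cat.), MeOH, reflux
Reagents that add atoms: butane-2,3-dione, CC(=O)C(C)=O; trimethyl orthoformate, COC(OC)OC
Why: Acid-catalysed acetalisation of the 1,2-diol with the 1,2-diketone under thermodynamic control gives the butane-2,3-diacetal in its single most stable chair, with both methoxy groups axial (double anomeric effect) and the chloromethyl group equatorial, so the diol stereocentre dictates the (2R,3R) configuration of the two new acetal centres.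

Step 10
Reactants: 13 (2R,3R,5R)-5-(chloromethyl)-2,3-dimethoxy-2,3-dimethyl-1,4-dioxane
Product: 14 (2R,3R)-2,3-dimethoxy-2,3-dimethyl-5-methylidene-1,4-dioxane
Conditions: KOtBu, THF, reflux
Reagents that add atoms: none
Why: Base-induced E2 elimination of HCl across the chloromethyl carbon and the adjacent ring C–H gives the exocyclic enol ether, which removes the original carbinol stereocentre while the two acetal centres keep the chirality.

Step 11
Reactants: 14 (2R,3R)-2,3-dimethoxy-2,3-dimethyl-5-methylidene-1,4-dioxane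
Product: 15 (5R,6R)-5,6-dimethoxy-5,6-dimethyl-1,4-dioxan-2-one
Conditions: O3, CH2Cl2, −78 °C; then Me2S
Reagents that add atoms: ozone, O=[O+][O-]
Why: Ozonolysis of the electron-rich exocyclic enol ether cleaves C=CH2 to the lactone carbonyl and gives the diacetal-protected glycolic acid lactone whose only stereocentres are the two acetal carbons.

Step 12
Reactants: 15 (5R,6R)-5,6-dimethoxy-5,6-dimethyl-1,4-dioxan-2-one; 11 (2E)-3-[(1S,3R,4R)-4-ethenyl-4-methyl-3-(prop-1-en-2-yl)cyclohexyl]but-2-enal
Product: 17 (3S,5R,6R)-3-{(1S,2E)-3-[(1S,3R,4R)-4-ethenyl-4-methyl-3-(prop-1-en-2-yl)cyclohexyl]-1-hydroxybut-2-en-1-yl}-5,6-dimethoxy-5,6-dimethyl-1,4-dioxan-2-one, via lithium enolate 16 (not isolated)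
Conditions: LiHMDS, THF, −78 °C; then 11, −78 °C; AcOH quench at −78 °C
Reagents that add atoms: none
Why: LiHMDS deprotonates C3 of 15 to the lithium enolate 16, whose E(O) geometry is fixed by the ring, and this adds 1,2 to the aldehyde of 11 through a closed six-membered Zimmerman–Traxler transition state, the closest known reaction type being the lithium aldol of diacetal-protected glycolate lactones with aldehydes, which gives anti-2,3-dihydroxy acid derivatives. No ring is closed in this step. The new centre at the dioxanone C3 (S, later C3 of the heptene chain) is controlled by the axial methoxy group at C5, which is 1,3-diaxial to the enolate carbon and blocks one face, so the aldehyde bonds from the opposite face and the new substituent ends up equatorial. The carbinol centre (S, later C4 of the chain) is controlled by the chair transition state, in which the ring-fixed E-enolate and the equatorial enal residue give the anti relationship between the ring oxygen and the new hydroxyl. The step needs 1,2- over 1,4-addition and addition over γ-deprotonation, which the β,β-disubstituted enal and the low temperature should secure, and it needs reagent control because the ring stereocentres of 11 are too remote to influence the new centres. Quenching with acetic acid at −78 °C should prevent retro-aldol equilibration.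

Step 13
Reactants: 17 (3S,5R,6R)-3-{(1S,2E)-3-[(1S,3R,4R)-4-ethenyl-4-methyl-3-(prop-1-en-2-yl)cyclohexyl]-1-hydroxybut-2-en-1-yl}-5,6-dimethoxy-5,6-dimethyl-1,4-dioxan-2-one
Product: 19 (3S,4S,5E)-6-[(1S,3R,4R)-4-ethenyl-4-methyl-3-(prop-1-en-2-yl)cyclohexyl]-2-methylhept-5-ene-2,3,4-triol, via mixed ketal 18 (not isolated)
Conditions: MeMgBr (excess), CeCl3, THF, −78 → 0 °C; aq. NH4Cl; then AcOH–THF–H2O, rt
Reagents that add atoms: methylmagnesium bromide, C[Mg]Br
Why: Methyl addition under organocerium conditions (which suppress enolisation and retro-aldol of the β-hydroxy lactone) opens the lactone and adds twice to give the tertiary carbinol, while the released hemiketal alkoxide expels methoxide and its ketone is methylated too, leaving the C3 oxygen as the acyclic mixed ketal 18 that mild aqueous acetic acid should hydrolyse to the triol without ionising the allylic alcohol or touching a stereocentre.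

Step 14
Reactants: 19 (3S,4S,5E)-6-[(1S,3R,4R)-4-ethenyl-4-methyl-3-(prop-1-en-2-yl)cyclohexyl]-2-methylhept-5-ene-2,3,4-triol
Product: 20 (3S,4S,5E)-6-[(1S,3R,4R)-4-ethenyl-4-methyl-3-(prop-1-en-2-yl)cyclohexyl]-2-hydroxy-2-methylhept-5-ene-3,4-diyl diacetate
Conditions: Ac2O, pyridine, DMAP (cat.), CH2Cl2, 0 °C → rt
Reagents that add atoms: acetic anhydride, CC(=O)OC(C)=O
Why: Acetylation with acetic anhydride and pyridine esterifies the two secondary hydroxyls, whereas the hindered tertiary hydroxyl should not react under these mild conditions, so the 3,4-diacetate with free C2–OH is obtained with all stereocentres unchanged.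

**Compound list**

1 | (S)-carvone, (5S)-2-methyl-5-(prop-1-en-2-yl)cyclohex-2-en-1-one | CC1=CC[C@@H](CC1=O)C(C)=C | starting material
2 | (5S)-5-acetyl-2-methylcyclohex-2-en-1-one | CC1=CC[C@@H](CC1=O)C(C)=O | intermediate
3 | (5S)-2-methyl-5-(2-methyl-1,3-dioxolan-2-yl)cyclohex-2-en-1-one | CC1=CC[C@@H](CC1=O)C2(C)OCCO2 | intermediate
4 | bromomagnesium (3R,5S)-2-methyl-5-(2-methyl-1,3-dioxolan-2-yl)-3-(prop-1-en-2-yl)cyclohex-1-en-1-olate | CC1=C(O[Mg]Br)C[C@@H](C2(C)OCCO2)C[C@@H]1C(C)=C | intermediate
5 | (2S,3R,5S)-2-(1-hydroxyethyl)-2-methyl-5-(2-methyl-1,3-dioxolan-2-yl)-3-(prop-1-en-2-yl)cyclohexan-1-one (carbinol epimers) | O=C1C[C@@H](C2(C)OCCO2)C[C@H](C(C)=C)[C@@]1(C)C(C)O | intermediate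
6 | (2R,3R,5S)-2-ethenyl-2-methyl-5-(2-methyl-1,3-dioxolan-2-yl)-3-(prop-1-en-2-yl)cyclohexan-1-one | O=C1C[C@@H](C2(C)OCCO2)C[C@H](C(C)=C)[C@@]1(C)C=C | intermediate
7 | 2-[(1R,3R,4R)-4-ethenyl-4-methyl-3-(prop-1-en-2-yl)cyclohexyl]-2-methyl-1,3-dioxolane | C=C[C@@]1(C)CC[C@@H](C2(C)OCCO2)C[C@@H]1C(C)=C | intermediate
8 | 1-[(1R,3R,4R)-4-ethenyl-4-methyl-3-(prop-1-en-2-yl)cyclohexyl]ethan-1-one (axial acetyl) | C=C[C@@]1(C)CC[C@@H](C(C)=O)C[C@@H]1C(C)=C | intermediate
9 | 1-[(1S,3R,4R)-4-ethenyl-4-methyl-3-(prop-1-en-2-yl)cyclohexyl]ethan-1-one (equatorial acetyl) | C=C[C@@]1(C)CC[C@H](C(C)=O)C[C@@H]1C(C)=C | intermediate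
10 | (2E)-3-[(1S,3R,4R)-4-ethenyl-4-methyl-3-(prop-1-en-2-yl)cyclohexyl]-N-methoxy-N-methylbut-2-enamide | C=C[C@@]1(C)CC[C@H](/C(C)=C/C(=O)N(C)OC)C[C@@H]1C(C)=C | intermediate
11 | (2E)-3-[(1S,3R,4R)-4-ethenyl-4-methyl-3-(prop-1-en-2-yl)cyclohexyl]but-2-enal | C=C[C@@]1(C)CC[C@H](/C(C)=C/C=O)C[C@@H]1C(C)=C | intermediate
12 | (R)-3-chloropropane-1,2-diol | OC[C@@H](O)CCl | starting material
13 | (2R,3R,5R)-5-(chloromethyl)-2,3-dimethoxy-2,3-dimethyl-1,4-dioxane | ClC[C@H]1CO[C@@](C)(OC)[C@](C)(OC)O1 | intermediate
14 | (2R,3R)-2,3-dimethoxy-2,3-dimethyl-5-methylidene-1,4-dioxane | C=C1CO[C@@](C)(OC)[C@](C)(OC)O1 | intermediate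
15 | (5R,6R)-5,6-dimethoxy-5,6-dimethyl-1,4-dioxan-2-one | O=C1CO[C@@](C)(OC)[C@](C)(OC)O1 | intermediate
16 | lithium (5R,6R)-5,6-dimethoxy-5,6-dimethyl-5,6-dihydro-1,4-dioxin-2-olate | [Li]OC1=CO[C@@](C)(OC)[C@](C)(OC)O1 | intermediate
17 | (3S,5R,6R)-3-{(1S,2E)-3-[(1S,3R,4R)-4-ethenyl-4-methyl-3-(prop-1-en-2-yl)cyclohexyl]-1-hydroxybut-2-en-1-yl}-5,6-dimethoxy-5,6-dimethyl-1,4-dioxan-2-one | C=C[C@@]1(C)CC[C@H](/C(C)=C/[C@H](O)[C@@H]2O[C@@](C)(OC)[C@](C)(OC)OC2=O)C[C@@H]1C(C)=C | intermediate
18 | (3S,4S,5E)-6-[(1S,3R,4R)-4-ethenyl-4-methyl-3-(prop-1-en-2-yl)cyclohexyl]-3-{[(2R)-3-hydroxy-2-methoxy-3-methylbutan-2-yl]oxy}-2-methylhept-5-ene-2,4-diol | C=C[C@@]1(C)CC[C@H](/C(C)=C/[C@H](O)[C@H](O[C@@](C)(OC)C(C)(C)O)C(C)(C)O)C[C@@H]1C(C)=C | intermediate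
19 | (3S,4S,5E)-6-[(1S,3R,4R)-4-ethenyl-4-methyl-3-(prop-1-en-2-yl)cyclohexyl]-2-methylhept-5-ene-2,3,4-triol | C=C[C@@]1(C)CC[C@H](/C(C)=C/[C@H](O)[C@H](O)C(C)(C)O)C[C@@H]1C(C)=C | intermediate
20 | (3S,4S,5E)-6-[(1S,3R,4R)-4-ethenyl-4-methyl-3-(prop-1-en-2-yl)cyclohexyl]-2-hydroxy-2-methylhept-5-ene-3,4-diyl diacetate | C=C[C@@]1(C)CC[C@H](/C(C)=C/[C@H](OC(C)=O)[C@H](OC(C)=O)C(C)(C)O)C[C@@H]1C(=C)C | target

**Step count and risks**

Total step count: 14 (steps 1–8 to the enal, steps 9–11 to the glycolate, steps 12–14 after the union).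
Longest linear sequence: 11 steps (steps 1–8, then 12–14).

Steps most likely to fail:

1. Step 12. The enolate may abstract a γ-proton of the enal instead of adding, the lithium aldolate may equilibrate by retro-aldol and lose the anti preference, or the facial shielding may be incomplete. The fallback sets out from 11: an L-proline-catalysed direct aldol with hydroxyacetone (DMSO, rt), whose enamine reacts at the hydroxyl-bearing carbon and is known to give the anti-(3S,4S) sense, should give the (3S,4S,5E)-3,4-dihydroxy methyl ketone F1. Methylmagnesium bromide with CeCl3 then adds once to the ketone, and the route is rejoined at 19.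

2. Step 5. Hydrazone formation at the neopentylic carbonyl may be incomplete, adventitious diimide may reduce the vinyl group, and hot hydroxide may move the terminal alkenes. The fallback sets out from 6: condensation with p-toluenesulfonohydrazide gives the tosylhydrazone F2, which is reduced with catecholborane and then heated with sodium acetate, so that the diazene intermediate loses sulfinate and nitrogen under near-neutral conditions. The route is rejoined at 7.

3. Step 4. The neopentylic alkoxysulfonium may ionise with a 1,2-shift or the β-hydroxy ketone may cleave by retro-aldol instead of eliminating, and upstream the hindered enolate may simply be protonated by acetaldehyde. The fallback sets out from 3: after the same copper-catalysed isopropenyl addition the enolate is trapped by conjugate addition to phenyl vinyl sulfoxide to give the 2-(phenylsulfinyl)ethyl ketone F3. Thermal syn-elimination of the sulfoxide (toluene, reflux, CaCO3) then unveils the vinyl group, and the route is rejoined at 6.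

Further compounds
F1 | step 12 | (3S,4S,5E)-6-[(1S,3R,4R)-4-ethenyl-4-methyl-3-(prop-1-en-2-yl)cyclohexyl]-3,4-dihydroxyhept-5-en-2-one | C=C[C@@]1(C)CC[C@H](/C(C)=C/[C@H](O)[C@H](O)C(C)=O)C[C@@H]1C(C)=C
F2 | step 5 | N'-[(2R,3R,5S)-2-ethenyl-2-methyl-5-(2-methyl-1,3-dioxolan-2-yl)-3-(prop-1-en-2-yl)cyclohexylidene]-4-methylbenzenesulfonohydrazide | Cc1ccc(cc1)S(=O)(=O)NN=C1C[C@@H](C2(C)OCCO2)C[C@H](C(C)=C)[C@@]1(C)C=C
F3 | step 4 | (2R,3R,5S)-2-methyl-5-(2-methyl-1,3-dioxolan-2-yl)-2-[2-(phenylsulfinyl)ethyl]-3-(prop-1-en-2-yl)cyclohexan-1-one | O=C1C[C@@H](C2(C)OCCO2)C[C@H](C(C)=C)[C@@]1(C)CCS(=O)c1ccccc1
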